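**Ret­rosynthetic overview**

The last C–C bond is the methylene bridge: the free ring carbon of the trione adds to the o-quinone methide released from an 8-(dimethylaminomethyl)chromene, itself built from butyrylphloroglucinol and prenal.
The strategy rests on the non-aromatisable 2-acetylcyclohexane-1,3,5-trione ring: its quaternary C-4 (methyl, geranyl) sits between the C-3 and C-5 carbonyl carbons, so the ring is a 3-acetyl-4-oxygenated 2-pyrone in which ring O-1 is replaced by the α-carbon of a 6-(sec-alkyl) side chain.
Key disconnection: the C-4–C-3(=O) bond of the trione. The racemic pyrone (as its 4-methyl ether) is opened by base to an acylketene/tertiary enolate held by a chiral ammonium ion, and C-acylation closes the carbocycle; both enantiomers converge through one achiral enolate.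
The pyrone comes from 4-hydroxy-6-methyl-2-pyrone by two lateral dianion alkylations (iodomethane, geranyl bromide), C-3 acetylation and O-methylation.
Ring order: pyrone (bought) → carbocyclic trione (key step); the 2H-pyran ring of the chromene is formed in the side branch; the last step forms no ring.

Key step: step 5

Remark: the pyrone 4-OH is capped as its methyl ether for the key step, because the pyronate anion would resist ring opening and an external alkoxide would strip the acetyl group by retro-Claisen cleavage; the ether is removed directly afterwards. Descriptors refer to the tautomers drawn: (S)-9, (R)-10 and (R)-17 have the same spatial arrangement, and the letter changes only because the CIP ranking of the two ring arms changes.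

**Step 1**
Reactants: 1 4-hydroxy-6-methyl-2H-pyran-2-one
Product: 2 6-ethyl-4-hydroxy-2H-pyran-2-one
Conditions: LDA (2.3 equiv), THF/DMPU, −78 °C; MeI (1.0 equiv), −78 → −30 °C; 1 M HCl
Reagents that add atoms: iodomethane, CI
Why: Two equivalents of LDA give the known lateral dianion of the 4-hydroxy-2-pyrone, and its most basic carbon, the C-6 methyl carbanion, is alkylated selectively by iodomethane (dianion alkylation).

**Step 2**
Reactants: 2 6-ethyl-4-hydroxy-2H-pyran-2-one; 3 geranyl bromide, (2E)-1-bromo-3,7-dimethylocta-2,6-diene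
Product: 4 rac-4-hydroxy-6-[(4E)-5,9-dimethyldeca-4,8-dien-2-yl]-2H-pyran-2-one
Conditions: LDA (2.3 equiv), THF/DMPU, −78 °C; 3 (1.0 equiv), −78 → −20 °C; 1 M HCl
Reagents that add atoms: none
Why: The same lateral dianion alkylation at the CH2 of the 6-ethyl group, an SN2 reaction with the allylic bromide that keeps the E-alkene; the new methine centre forms racemic, which is intended because step 5 erases it.

**Step 3**
Reactants: 4 rac-4-hydroxy-6-[(4E)-5,9-dimethyldeca-4,8-dien-2-yl]-2H-pyran-2-one
Product: 6 rac-3-acetyl-4-hydroxy-6-[(4E)-5,9-dimethyldeca-4,8-dien-2-yl]-2H-pyran-2-one, via pyranyl acetate 5 (not isolated)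
Conditions: AcOH, DCC, DMAP (0.2 equiv), toluene, rt → 60 °C
Reagents that add atoms: acetic acid, CC(=O)O
Why: Steglich-type O-acetylation of the 4-hydroxyl is followed by a DMAP-mediated O-to-C acyl shift (Fries-type rearrangement) to C-3, the established route to 3-acyl-4-hydroxy-2-pyrones.

**Step 4**
Reactants: 6 rac-3-acetyl-4-hydroxy-6-[(4E)-5,9-dimethyldeca-4,8-dien-2-yl]-2H-pyran-2-one
Product: 7 rac-3-acetyl-4-methoxy-6-[(4E)-5,9-dimethyldeca-4,8-dien-2-yl]-2H-pyran-2-one
Conditions: TMSCHN2, MeOH/toluene (1:4), 0 °C → rt
Reagents that add atoms: (trimethylsilyl)diazomethane, C[Si](C)(C)C=[N+]=[N-]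
Why: The acidic chelated enol protonates the diazoalkane and is O-methylated at O-4 under neutral conditions (diazomethane-type methylation), so the base-sensitive side-chain methine is left alone; a 2-methoxy-4-pyrone isomer, if formed, should be separable.

**Step 5**
Reactants: 7 rac-3-acetyl-4-methoxy-6-[(4E)-5,9-dimethyldeca-4,8-dien-2-yl]-2H-pyran-2-one
Product: 9 (S)-4-acetyl-5-hydroxy-3-methoxy-6-methyl-6-[(2E)-3,7-dimethylocta-2,6-dien-1-yl]cyclohexa-2,4-dien-1-one, via acylketene enolate 8 (not isolated)
Conditions: 3,4,5-trifluorophenyl-NAS bromide (10 mol %), powdered Cs2CO3 (3 equiv), 4 Å MS, toluene (0.02 M), 25 → 45 °C; cold 0.5 M HCl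
Reagents that add atoms: none
Why: Proposed new method: powdered Cs2CO3 with the chiral ammonium salt should remove the side-chain methine proton of 7, which is vinylogous to the lactone and acetyl carbonyls, so that the racemic centre is erased in a planar trienolate paired with the chiral cation, and this anion, an acetoacetate-type ester enolate at C-3/C-2, should open by E1cB cleavage of the O-1–C-2 bond to the acylketene 8, in which the ring-derived cis C-4=C-5 bond keeps the tetrasubstituted enolate carbon beside the ketene carbon. Attack of that enolate carbon on the ketene carbon, a 6-(enolendo)-exo-dig C-acylation that can also be read as 6π electrocyclisation of the oxidotrienylketene, forms the bond from the quaternary carbon to the carbonyl carbon and closes the carbocycle, so that ring O-1 has been exchanged for carbon. The closest known reactions are the base-induced rearrangement of enol lactones to cyclic 1,3-diones, E1cB ketene formation from acetoacetate-type ester enolates, the ring closure of dienylketenes to cyclohexa-2,4-dienones and, for the asymmetric part, ion-pair-controlled Steglich-type O-to-C acyl shifts that build quaternary carbons; the combination on a pyrone is not known. The one new stereocentre, C-6 of 9, is set by the enolate face that the ammonium cation leaves open, both enantiomers of 7 converging through the same achiral anion, and the catalyst antipode that leads to (S)-9 has to be fixed in a first screen. The step needs C- over O-acylation and side-chain over acetyl deprotonation: O-attack only returns the pyrone anion and is reversible while C-attack ends in a stabilised β-tricarbonyl enolate, and the side-chain anion is the more delocalised of the two. The methyl ether keeps the pyrone neutral, and no free alkoxide is present that could strip the acetyl group by retro-Claisen cleavage.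

**Step 6**
Reactants: 9 (S)-4-acetyl-5-hydroxy-3-methoxy-6-methyl-6-[(2E)-3,7-dimethylocta-2,6-dien-1-yl]cyclohexa-2,4-dien-1-one
Product: 10 (R)-2-acetyl-3,5-dihydroxy-4-methyl-4-[(2E)-3,7-dimethylocta-2,6-dien-1-yl]cyclohexa-2,5-dien-1-one (enol form of 2-acetyl-4-geranyl-4-methylcyclohexane-1,3,5-trione)
Conditions: LiCl (5 equiv), DMSO, 90 °C; 0.5 M HCl
Reagents that add atoms: none
Why: Chloride demethylates the vinylogous methyl ester by SN2 attack at the methyl group (Krapcho-type dealkylation) with the stabilised β-triketonate as leaving group, so the geranyl alkenes and the quaternary stereocentre, which has no enolisable hydrogen, are not touched.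

**Step 7**
Reactants: 11 2,4,6-trihydroxybutyrophenone (butyrylphloroglucinol); 12 3-methylbut-2-enal (prenal)
Product: 14 1-(5,7-dihydroxy-2,2-dimethyl-2H-chromen-6-yl)butan-1-one, via dienone quinone methide 13 (not isolated)
Conditions: EDDA (10 mol %), 12 (1.0 equiv), toluene, 100 °C
Reagents that add atoms: none
Why: Amine-salt-catalysed Knoevenagel-type condensation at a free ring carbon gives the dienone 13, which should close by oxa-6π electrocyclisation through the non-chelated oxygen para to the acyl group (formal [3+3] chromene annulation); one equivalent of prenal limits double annulation.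

**Step 8**
Reactants: 14 1-(5,7-dihydroxy-2,2-dimethyl-2H-chromen-6-yl)butan-1-one
Product: 15 1-{8-[(dimethylamino)methyl]-5,7-dihydroxy-2,2-dimethyl-2H-chromen-6-yl}butan-1-one
Conditions: 37% aq. CH2O, 40% aq. Me2NH, EtOH, 0 °C → rt
Reagents that add atoms: formaldehyde, C=O; dimethylamine, CNC
Why: Phenolic Mannich reaction, in which the iminium ion attacks C-8, the only unsubstituted and strongly activated aromatic position.

**Step 9**
Reactants: 10 (R)-2-acetyl-3,5-dihydroxy-4-methyl-4-[(2E)-3,7-dimethylocta-2,6-dien-1-yl]cyclohexa-2,5-dien-1-one; 15 1-{8-[(dimethylamino)methyl]-5,7-dihydroxy-2,2-dimethyl-2H-chromen-6-yl}butan-1-one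
Product: 17 (4R)-2-acetyl-6-[(6-butanoyl-5,7-dihydroxy-2,2-dimethyl-2H-chromen-8-yl)methyl]-3,5-dihydroxy-4-methyl-4-[(2E)-3,7-dimethylocta-2,6-dien-1-yl]cyclohexa-2,5-dien-1-one (CNP0203748.1), via o-quinone methide 16 (not isolated)
Conditions: toluene, 80 °C, argon sweep; 0.5 M HCl wash
Reagents that add atoms: none
Why: The acidic trione protonates the benzylic amine, dimethylamine is lost in a retro-Mannich elimination to the o-quinone methide 16, and the trione enol adds through its only unsubstituted ring carbon in a Michael addition that restores the aromatic ring; the quaternary stereocentre is remote and unchanged.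

**Compound list**

1 | 4-hydroxy-6-methyl-2H-pyran-2-one | CC1=CC(O)=CC(=O)O1 | starting material
2 | 6-ethyl-4-hydroxy-2H-pyran-2-one | CCC1=CC(O)=CC(=O)O1 | intermediate
3 | geranyl bromide, (2E)-1-bromo-3,7-dimethylocta-2,6-diene | BrC/C=C(\C)CCC=C(C)C | starting material
4 | rac-4-hydroxy-6-[(4E)-5,9-dimethyldeca-4,8-dien-2-yl]-2H-pyran-2-one | CC(C/C=C(\C)CCC=C(C)C)C1=CC(O)=CC(=O)O1 | intermediate
5 | rac-6-[(4E)-5,9-dimethyldeca-4,8-dien-2-yl]-2-oxo-2H-pyran-4-yl acetate (not isolated) | CC(C/C=C(\C)CCC=C(C)C)C1=CC(OC(C)=O)=CC(=O)O1 | intermediate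
6 | rac-3-acetyl-4-hydroxy-6-[(4E)-5,9-dimethyldeca-4,8-dien-2-yl]-2H-pyran-2-one | CC(=O)C1=C(O)C=C(C(C)C/C=C(\C)CCC=C(C)C)OC1=O | intermediate
7 | rac-3-acetyl-4-methoxy-6-[(4E)-5,9-dimethyldeca-4,8-dien-2-yl]-2H-pyran-2-one | CC(=O)C1=C(OC)C=C(C(C)C/C=C(\C)CCC=C(C)C)OC1=O | intermediate
8 | acylketene enolate O=C=C(Ac)–C(OMe)=CH–C(O−)=C(CH3)(geranyl), ring-derived cis C=C, ammonium counter-ion (not isolated) | CC(=O)C(=C=O)/C(OC)=C\C([O-])=C(C)C/C=C(\C)CCC=C(C)C | intermediate
9 | (S)-4-acetyl-5-hydroxy-3-methoxy-6-methyl-6-[(2E)-3,7-dimethylocta-2,6-dien-1-yl]cyclohexa-2,4-dien-1-one | COC1=CC(=O)[C@@](C)(C/C=C(\C)CCC=C(C)C)C(O)=C1C(C)=O | intermediate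
10 | (R)-2-acetyl-3,5-dihydroxy-4-methyl-4-[(2E)-3,7-dimethylocta-2,6-dien-1-yl]cyclohexa-2,5-dien-1-one | O=C1C=C(O)[C@@](C)(C/C=C(\C)CCC=C(C)C)C(O)=C1C(C)=O | intermediate
11 | 2,4,6-trihydroxybutyrophenone | CCCC(=O)c1c(O)cc(O)cc1O | starting material
12 | 3-methylbut-2-enal | CC(C)=CC=O | starting material
13 | 2-butanoyl-3,5-dihydroxy-6-(3-methylbut-2-en-1-ylidene)cyclohexa-2,4-dien-1-one type dienone quinone methide (not isolated) | CCCC(=O)C1=C(O)C(=CC=C(C)C)C(=O)C=C1O | intermediate
14 | 1-(5,7-dihydroxy-2,2-dimethyl-2H-chromen-6-yl)butan-1-one | CCCC(=O)c1c(O)c2C=CC(C)(C)Oc2cc1O | intermediate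
15 | 1-{8-[(dimethylamino)methyl]-5,7-dihydroxy-2,2-dimethyl-2H-chromen-6-yl}butan-1-one | CCCC(=O)c1c(O)c2C=CC(C)(C)Oc2c(CN(C)C)c1O | intermediate
16 | 6-butanoyl-5-hydroxy-2,2-dimethyl-8-methylidene-2H-chromen-7(8H)-one, o-quinone methide (not isolated) | CCCC(=O)C1=C(O)C2=C(OC(C)(C)C=C2)C(=C)C1=O | intermediate
17 | (4R)-2-acetyl-6-[(6-butanoyl-5,7-dihydroxy-2,2-dimethyl-2H-chromen-8-yl)methyl]-3,5-dihydroxy-4-methyl-4-[(2E)-3,7-dimethylocta-2,6-dien-1-yl]cyclohexa-2,5-dien-1-one | CCCC(=O)c1c(O)c2c(c(CC3=C(O)[C@@](C)(C/C=C(\C)CCC=C(C)C)C(O)=C(C(C)=O)C3=O)c1O)OC(C)(C)C=C2 | target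

**Step count and risks**

Total steps: 9. Longest linear sequence: 7 (steps 1–6 and 9).

Steps most likely to fail:

Step 5 (proposed new method). The side-chain anion may stay closed as the pyrone, the ketene may be lost to intermolecular acylation, or the ring closure may proceed with poor facial selectivity. The fallback sets out from geranyl bromide 3 and returns to the route at 10. Dearomatising C-alkylation of 1-(2,4,6-trihydroxy-3-methylphenyl)ethan-1-one F1 with 3 (NaOMe, MeOH, 0 °C) at the methyl-bearing ring carbon should give racemic 2-acetyl-4-geranyl-4-methylcyclohexane-1,3,5-trione F2, to be freed from the aromatic C-geranyl isomer by chromatography. Preparative HPLC on a polysaccharide chiral stationary phase then supplies the (R)-enantiomer, which is 10.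

Step 7. The electrocyclisation may close through the chelated ortho oxygen to the 8-acyl chromene, or a second annulation may follow. The fallback sets out from 11 and returns at 14. O-alkylation of the most acidic, non-chelated para hydroxyl with 3-chloro-3-methylbut-1-yne (K2CO3, KI, CuI cat., acetone, reflux) gives the aryl propargyl ether 1-[2,6-dihydroxy-4-(2-methylbut-3-yn-2-yloxy)phenyl]butan-1-one F3. Heating F3 in xylene triggers the aryl propargyl ether Claisen rearrangement and ring closure, in which the ether oxygen becomes the ring oxygen, to give 14.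

Step 9. The quinone methide may form slowly, be captured at oxygen, or the halves of the product may exchange by retro-Michael and re-addition under the amine released. The fallback sets out from 10 and 14 and returns at 17, with the polarity reversed. Mannich reaction of 10 (CH2O, Me2NH, EtOH) gives the trione Mannich base (R)-2-acetyl-6-[(dimethylamino)methyl]-3,5-dihydroxy-4-methyl-4-geranylcyclohexa-2,5-dien-1-one F4. Warmed with 14 in toluene, F4 loses dimethylamine to the exocyclic enone (S)-2-acetyl-3-hydroxy-4-methyl-6-methylidene-4-geranylcyclohex-2-ene-1,5-dione F5, which the nucleophilic C-8 of the chromene phenol traps in a Michael/Friedel–Crafts addition.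

Further compounds
F1 | step 5 | 1-(2,4,6-trihydroxy-3-methylphenyl)ethan-1-one | CC(=O)c1c(O)cc(O)c(C)c1O
F2 | step 5 | rac-2-acetyl-3,5-dihydroxy-4-methyl-4-[(2E)-3,7-dimethylocta-2,6-dien-1-yl]cyclohexa-2,5-dien-1-one | CC(=O)C1=C(O)C(C)(C/C=C(\C)CCC=C(C)C)C(O)=CC1=O
F3 | step 7 | 1-[2,6-dihydroxy-4-(2-methylbut-3-yn-2-yloxy)phenyl]butan-1-one | CCCC(=O)c1c(O)cc(OC(C)(C)C#C)cc1O
F4 | step 9 | (R)-2-acetyl-6-[(dimethylamino)methyl]-3,5-dihydroxy-4-methyl-4-[(2E)-3,7-dimethylocta-2,6-dien-1-yl]cyclohexa-2,5-dien-1-one | CN(C)CC1=C(O)[C@@](C)(C/C=C(\C)CCC=C(C)C)C(O)=C(C(C)=O)C1=O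
F5 | step 9 | (S)-2-acetyl-3-hydroxy-4-methyl-6-methylidene-4-[(2E)-3,7-dimethylocta-2,6-dien-1-yl]cyclohex-2-ene-1,5-dione | C=C1C(=O)[C@@](C)(C/C=C(\C)CCC=C(C)C)C(O)=C(C(C)=O)C1=O
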